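I was asked how far the electrophile gets in 10 h at two scavenger charges, and whether the scavenger shows in that figure at all.

in all of them: electrophile 0.46 M
- west: nucleophile 0.46 M; scavenger 0.27 M; run made earlier
- north-east: nucleophile 0.46 M; scavenger 0.57 M; run made earlier
- Thursday's: nucleophile 0.460 M; scavenger 0.460 M; time 10 h
- Wednesday's: nucleophile 0.460 M; scavenger 0.230 M; time 10 h

- west (time / h: electrophile / %, product / %): 0.833: 90.4, 8.7; 1.33: 88.5, 10.0; 2.00: 84.1, 14.9; 3.00: 79.3, 20.9; 4.00: 76.2, 22.3; 6.00: 73.6, 28.1; 10.0: 64.6, 34.4
- north-east (time / h: electrophile / %, product / %): 0.833: 91.5, 5.9; 1.33: 88.5, 12.1; 2.00: 84.9, 15.3; 3.00: 80.3, 20.7; 4.00: 77.3, 24.6; 6.00: 71.0, 27.6; 10.0: 63.3, 35.3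

(standard deviation of a reading: 1 percentage point)

- for acid set free the idle adduct is counted in
- reactions considered so far: electrophile + nucleophile -> acid set free + product; nucleophile + acid set free <-> protonated nucleophile; acid set free + scavenger -> scavenged by-product; 2 nucleophile -> homo dimer; nucleophile + acid set free <-> idle adduct

* part of the electrophile that has reacted at the end, Thursday's
* part of the electrophile that has reacted at the end, Wednesday's
* what raising the concentration of scavenger from its lowest to its highest value here does to the part of the electrophile that has reacted (changes below 5 percentage points count as none) (it falls / it rises / no change)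

By its first step the electrophile falls with a pseudo-first-order constant that follows c(nucleophile), so I read that constant as a pace from the earlier runs, taking the two together. Over the first reading it was 0.114 h⁻¹, and over the last interval 0.0307 h⁻¹. A flask keeping the first pace throughout would have reacted 68.0 % at 10 h, and one at the last pace from the start 26.4 %. I expected the new flasks to lie between them, because the first pace was faster than the last.

So I replaced the curve by its mean: the mean clock, minus the logarithm of the fraction of electrophile left, divided by the time, 0.0447 h⁻¹. Its error showed at 6.00 h, where it says 23.5 % and the earlier runs read 26.4 % and 29.0 %, so I used it at 10 h, where it was measured. There it gave me 36.1 % for both new flasks.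

The forecast said 36 % for Thursday's flask, 35.5 % for Wednesday's and no change, holding that “doubling the scavenger does nothing measurable”. For Wednesday's flask my figure stood slightly higher.

Thursday's flask gave 35.3 % and Wednesday's 33.9 %, so the answer on raising the scavenger was no change: a change of 1.4 percentage points, under the 5 points that counts, and 55.1 % of Wednesday's scavenger was still free at the end.

    electrophile + nucleophile → acid set free + product (k = 0.00459 M⁻¹ min⁻¹)
    nucleophile + acid set free ⇌ protonated nucleophile, settled at all times (K = 44.6 M⁻¹)
    acid set free + scavenger → scavenged by-product (k = 0.205 M⁻¹ min⁻¹)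
    2 nucleophile → homo dimer (k = 0.00509 M⁻¹ min⁻¹)
    nucleophile + acid set free ⇌ idle adduct, settled at all times (K = 57.2 M⁻¹)

Wednesday's own mean clock was 0.0414 h⁻¹, beside the carried 0.0447 h⁻¹. With the other charges and the time held, Wednesday's answer has moved by 5 points at 0.597 M of nucleophile, and a flask like Wednesday's with 1.2 M of nucleophile reached 52.6 %. That flask held 2.61 times Wednesday's nucleophile charge, and its mean clock stood at 1.67 times 0.0447 h⁻¹.

The numbers in the tables were computed for substances that don't exist, noise included.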